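**Assumption:** silylating agents, MeI, DMF, boron reagents, oxidants and catalysts are treated as reagents; 7'' is the benzylic carbinol carbon and 8'' the ether-bearing carbon. The route is a paper design and has not been run.

## Retrosynthetic overview

1. The flavone C2–C1' bond is made last-but-one by a Pd(II) dehydrogenation/oxidative boron-Heck union of an A-ring chromanone with a B/C-ring aryl boronate.
2. The boronate comes from Ir-catalysed C–H borylation of the protected threo β-aryl ether diol.
3. Both stereocentres (7''S, 8''S) are set in one Ru transfer hydrogenation with dynamic kinetic resolution of an α-aryloxy-β-keto ester (the proposed new step); the C8''–O bond comes from Rh-carbenoid O–H insertion.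
4. Building blocks: resorcinol (A ring and B ring), 4-bromophenol, ethyl diazoacetate (C8'', C9''), 3-chloropropanoic acid (C2–C4).
5. Ring order: the three benzene rings are bought; the only ring built is the pyranone (chromanone in step 14, aromatised to the chromen-4-one in step 16).

## Route

**Branch C (C ring, C7''–C9'')**

Step 1
Reactants: 1, 4-bromophenol
Product: 2, (4-bromophenoxy)triisopropylsilane
Conditions: TIPSCl, imidazole, DMF, rt
Reagents that add atoms: triisopropylsilyl chloride, CC(C)[Si](Cl)(C(C)C)C(C)C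
Why: Standard phenol silylation; the TIPS ether survives BuLi, LDA, hydride and hot Pd/Ir steps and is removed by fluoride at the end.

Step 2
Reactants: 2
Product: 3, 4-(triisopropylsilyloxy)benzaldehyde
Conditions: n-BuLi, THF, −78 °C; DMF; aq. NH4Cl
Reagents that add atoms: N,N-dimethylformamide, CN(C)C=O (CHO carbon and oxygen)
Why: Br–Li exchange followed by Bouveault formylation of the aryllithium.

Step 3
Reactants: 3; 4, ethyl diazoacetate
Product: 5, ethyl 2-diazo-3-hydroxy-3-[4-(triisopropylsilyloxy)phenyl]propanoate (racemic)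
Conditions: LDA, THF, −78 °C; AcOH quench
Reagents that add atoms: none
Why: Aldol-type addition of ethyl lithiodiazoacetate to the aldehyde; the carbinol is racemic and is erased in step 4.

Step 4
Reactants: 5
Product: 6, ethyl 2-diazo-3-oxo-3-[4-(triisopropylsilyloxy)phenyl]propanoate
Conditions: Dess–Martin periodinane, CH2Cl2, 0 °C to rt
Reagents that add atoms: none
Why: Dess–Martin oxidation of the β-hydroxy-α-diazo ester to the acceptor/acceptor diazo compound; the diazo group tolerates the oxidant.

**Branch B (B ring)**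

Step 5
Reactants: 7, resorcinol (benzene-1,3-diol)
Product: 8, 1,3-dimethoxybenzene
Conditions: MeI, K2CO3, acetone, reflux
Reagents that add atoms: iodomethane, CI
Why: Williamson ether synthesis; these methyls become the 3',5'-OMe groups.

Step 6
Reactants: 8
Product: 9, 2,6-dimethoxyphenol
Conditions: n-BuLi, THF, 0 °C to rt; B(OMe)3, −78 °C to rt; AcOH, 30% H2O2, 0 °C
Reagents that add atoms: hydrogen peroxide, OO (phenol oxygen)
Why: Directed ortho-metalation at C2 between the two OMe groups, borylation and oxidative C–B cleavage give the phenol.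

**Trunk**

Step 7
Reactants: 6; 9
Product: 10, ethyl 2-(2,6-dimethoxyphenoxy)-3-oxo-3-[4-(triisopropylsilyloxy)phenyl]propanoate (racemic, epimerisable at C2)
Conditions: Rh2(OAc)4 (1 mol%), toluene, 80 °C, slow addition of 6
Reagents that add atoms: none
Why: Rh(II)-carbenoid O–H insertion: the electrophilic carbenoid is trapped by the phenol O–H and forms the C8''–O–C4' ether bond with loss of N2.

Step 8
Reactants: 10
Product: 11, ethyl (2R,3S)-2-(2,6-dimethoxyphenoxy)-3-hydroxy-3-[4-(triisopropylsilyloxy)phenyl]propanoate (syn/threo)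
Conditions: RuCl(p-cymene)[(R,R)-TsDPEN] (2 mol%), HCO2H/Et3N (5:2), CH2Cl2, 30–35 °C
Reagents that add atoms: none
Why: Proposed new method: Noyori–Ikariya asymmetric transfer hydrogenation with dynamic kinetic resolution, extended to an α-(2,6-dimethoxyaryloxy) β-keto ester (closest known reaction type: transfer-hydrogenation DKR of α-alkoxy and α-amido β-keto esters); the doubly activated α-H epimerises fast in HCO2H/Et3N, the (R,R)-Ru–H/N–H delivers hydride outer-sphere to the aryl-ketone face fixed by the arene CH/π contact (giving 3S), and only the 2R epimer can place the C–OAr bond anti to the incoming hydride (Felkin–Anh), so both stereocentres are set as the syn (2R,3S) ester.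

Step 9
Reactants: 11
Product: 12, (1S,2S)-2-(2,6-dimethoxyphenoxy)-1-[4-(triisopropylsilyloxy)phenyl]propane-1,3-diol
Conditions: LiBH4, THF (MeOH 1 equiv), 0 °C to rt
Reagents that add atoms: none
Why: Hydride reduction of the α-aryloxy-β-hydroxy ester to the primary alcohol; no stereocentre is touched (2R becomes 2S only through the CIP priority change).

Step 10
Reactants: 12
Product: 13, (1S,2S)-1,3-bis(tert-butyldimethylsilyloxy)-2-(2,6-dimethoxyphenoxy)-1-[4-(triisopropylsilyloxy)phenyl]propane
Conditions: TBSOTf, 2,6-lutidine, CH2Cl2, 0 °C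
Reagents that add atoms: tert-butyldimethylsilyl triflate, CC(C)(C)[Si](C)(C)OS(=O)(=O)C(F)(F)F
Why: Silylation of both alcohols so the benzylic carbinol survives the Ir step and the Pd(II)/O2 coupling.

Step 11
Reactants: 13
Product: 14, 2-[4-({(1S,2S)-1,3-bis(tert-butyldimethylsilyloxy)-1-[4-(triisopropylsilyloxy)phenyl]propan-2-yl}oxy)-3,5-dimethoxyphenyl]-4,4,5,5-tetramethyl-1,3,2-dioxaborolane
Conditions: [Ir(OMe)(cod)]2 (2.5 mol%), dtbpy (5 mol%), B2pin2, THF, 80 °C
Reagents that add atoms: bis(pinacolato)diboron, CC1(C)OB(OC1(C)C)B1OC(C)(C)C(C)(C)O1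
Why: Sterically controlled Ir-catalysed C–H borylation: the C–H para to the ether oxygen is the only arene C–H without an ortho substituent, and the 1,4-disubstituted C ring is blocked by its bulky groups.

**Branch A (A ring and C2–C4)**

Step 12
Reactants: 7, resorcinol
Product: 15, 1,3-bis(tert-butyldimethylsilyloxy)benzene
Conditions: TBSCl, imidazole, DMF, rt
Reagents that add atoms: tert-butyldimethylsilyl chloride, CC(C)(C)[Si](C)(C)Cl
Why: Silylation removes the acidic O–H groups and makes C2, C4 and C6 sterically inaccessible for the next step.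

Step 13
Reactants: 15
Product: 16, 3,5-bis(tert-butyldimethylsilyloxy)phenol
Conditions: [Ir(OMe)(cod)]2 (1 mol%), dtbpy (2 mol%), B2pin2, hexane, 80 °C; then Oxone, acetone/H2O, rt
Reagents that add atoms: Oxone (potassium peroxymonosulfate), [K+].[O-]S(=O)(=O)OO (phenol oxygen)
Why: One-pot Ir-catalysed C–H borylation at C5 (the only C–H not ortho to a substituent) and ipso-oxidation installs the third A-ring oxygen.

Step 14
Reactants: 16; 17, 3-chloropropanoic acid
Product: 18, 5,7-dihydroxychroman-4-one
Conditions: TfOH, 80 °C; then 2 M NaOH, 0 °C to rt; HCl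
Reagents that add atoms: none
Why: Friedel–Crafts acylation in TfOH (the TBS ethers are cleaved in situ and all ring positions are equivalent), then intramolecular Williamson closure of the ortho-phenoxide onto the chloride forms the pyranone ring.

Step 15
Reactants: 18
Product: 19, 5,7-bis(tert-butyldimethylsilyloxy)chroman-4-one
Conditions: TBSOTf, 2,6-lutidine, CH2Cl2, −78 to 0 °C; mild acidic work-up
Reagents that add atoms: tert-butyldimethylsilyl triflate, CC(C)(C)[Si](C)(C)OS(=O)(=O)C(F)(F)F
Why: Silyl triflate is needed for the chelated 5-OH; masking it prevents O,O-chelation of Pd in step 16, and any silyl enol ether is hydrolysed on work-up.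

**Union and end game**

Step 16
Reactants: 14; 19 (2 equiv)
Product: 20, 5,7-bis(tert-butyldimethylsilyloxy)-2-[4-({(1S,2S)-1,3-bis(tert-butyldimethylsilyloxy)-1-[4-(triisopropylsilyloxy)phenyl]propan-2-yl}oxy)-3,5-dimethoxyphenyl]-4H-chromen-4-one (any 5-O-desilylated material is carried forward; it converges in step 17)
Conditions: Pd(TFA)2 (15 mol%), 5-nitro-1,10-phenanthroline (20 mol%), DMSO, O2 (1 atm), 100 °C; 19 pre-heated, then 14 added
Reagents that add atoms: none
Why: One-pot Pd(II) aerobic dehydrogenation of the chromanone to the chromone, oxidative boron-Heck addition of aryl–Pd across C2=C3 (aryl to the β-carbon C2) and re-dehydrogenation give the flavone and form the C2–C1' bond; the silylated side chain is inert.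

Step 17
Reactants: 20
Product: 21, (7''S,8''S)-target: 5,7-dihydroxy-2-[4-({(1S,2S)-1,3-dihydroxy-1-(4-hydroxyphenyl)propan-2-yl}oxy)-3,5-dimethoxyphenyl]-4H-chromen-4-one
Conditions: TBAF/AcOH (1:1, 8 equiv), THF, 0 °C to rt
Reagents that add atoms: none
Why: Buffered fluoride cleaves all five silyl ethers without base-induced quinone-methide chemistry at the p-hydroxybenzylic carbinol; the stereocentres are untouched.

## Compound list

1 | 4-bromophenol | Oc1ccc(Br)cc1 | starting material
2 | (4-bromophenoxy)triisopropylsilane | CC(C)[Si](Oc1ccc(Br)cc1)(C(C)C)C(C)C | intermediate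
3 | 4-(triisopropylsilyloxy)benzaldehyde | CC(C)[Si](Oc1ccc(C=O)cc1)(C(C)C)C(C)C | intermediate
4 | ethyl diazoacetate | CCOC(=O)C=[N+]=[N-] | starting material
5 | ethyl 2-diazo-3-hydroxy-3-[4-(triisopropylsilyloxy)phenyl]propanoate (racemic) | CCOC(=O)C(=[N+]=[N-])C(O)c1ccc(O[Si](C(C)C)(C(C)C)C(C)C)cc1 | intermediate
6 | ethyl 2-diazo-3-oxo-3-[4-(triisopropylsilyloxy)phenyl]propanoate | CCOC(=O)C(=[N+]=[N-])C(=O)c1ccc(O[Si](C(C)C)(C(C)C)C(C)C)cc1 | intermediate
7 | resorcinol | Oc1cccc(O)c1 | starting material
8 | 1,3-dimethoxybenzene | COc1cccc(OC)c1 | intermediate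
9 | 2,6-dimethoxyphenol | COc1cccc(OC)c1O | intermediate
10 | ethyl 2-(2,6-dimethoxyphenoxy)-3-oxo-3-[4-(triisopropylsilyloxy)phenyl]propanoate (racemic) | CCOC(=O)C(Oc1c(OC)cccc1OC)C(=O)c1ccc(O[Si](C(C)C)(C(C)C)C(C)C)cc1 | intermediate
11 | ethyl (2R,3S)-2-(2,6-dimethoxyphenoxy)-3-hydroxy-3-[4-(triisopropylsilyloxy)phenyl]propanoate | COc1cccc(OC)c1O[C@@H](C(=O)OCC)[C@@H](O)c1ccc(O[Si](C(C)C)(C(C)C)C(C)C)cc1 | intermediate
12 | (1S,2S)-2-(2,6-dimethoxyphenoxy)-1-[4-(triisopropylsilyloxy)phenyl]propane-1,3-diol | COc1cccc(OC)c1O[C@@H](CO)[C@@H](O)c1ccc(O[Si](C(C)C)(C(C)C)C(C)C)cc1 | intermediate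
13 | (1S,2S)-1,3-bis(TBS-oxy)-2-(2,6-dimethoxyphenoxy)-1-[4-(TIPS-oxy)phenyl]propane | COc1cccc(OC)c1O[C@@H](CO[Si](C)(C)C(C)(C)C)[C@@H](O[Si](C)(C)C(C)(C)C)c1ccc(O[Si](C(C)C)(C(C)C)C(C)C)cc1 | intermediate
14 | pinacol boronate of 13, boron para to the ether oxygen on the dimethoxyaryl ring | COc1cc(B2OC(C)(C)C(C)(C)O2)cc(OC)c1O[C@@H](CO[Si](C)(C)C(C)(C)C)[C@@H](O[Si](C)(C)C(C)(C)C)c1ccc(O[Si](C(C)C)(C(C)C)C(C)C)cc1 | intermediate
15 | 1,3-bis(tert-butyldimethylsilyloxy)benzene | CC(C)(C)[Si](C)(C)Oc1cccc(O[Si](C)(C)C(C)(C)C)c1 | intermediate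
16 | 3,5-bis(tert-butyldimethylsilyloxy)phenol | CC(C)(C)[Si](C)(C)Oc1cc(O)cc(O[Si](C)(C)C(C)(C)C)c1 | intermediate
17 | 3-chloropropanoic acid | OC(=O)CCCl | starting material
18 | 5,7-dihydroxychroman-4-one | O=C1CCOc2cc(O)cc(O)c12 | intermediate
19 | 5,7-bis(tert-butyldimethylsilyloxy)chroman-4-one | O=C1CCOc2cc(O[Si](C)(C)C(C)(C)C)cc(O[Si](C)(C)C(C)(C)C)c12 | intermediate
20 | fully silylated flavonolignan (5,7-di-OTBS; 7'',9''-di-OTBS; 4''-OTIPS; 7''S,8''S) | COc1cc(-c2cc(=O)c3c(O[Si](C)(C)C(C)(C)C)cc(O[Si](C)(C)C(C)(C)C)cc3o2)cc(OC)c1O[C@@H](CO[Si](C)(C)C(C)(C)C)[C@@H](O[Si](C)(C)C(C)(C)C)c1ccc(O[Si](C(C)C)(C(C)C)C(C)C)cc1 | intermediate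
21 | (−)-(7''S,8''S)-4'',5,7-trihydroxy-3',5'-dimethoxy-4',8''-oxyflavonolignan-7'',9''-diol | COc1cc(-c2cc(=O)c3c(O)cc(O)cc3o2)cc(OC)c1O[C@@H](CO)[C@@H](O)c1ccc(O)cc1 | target

## Step count and risks

Total steps: 17. Longest linear sequence: 11 (steps 1–4, 7–11, 16, 17).

Three steps most likely to fail:

1. **Step 8 (proposed new transfer-hydrogenation DKR).** The bulky 2,6-dimethoxyphenoxy group may erode dr/ee or slow the reduction relative to racemisation. Fallback (known chemistry): Evans boron syn-glycolate aldol of (R)-4-benzyl-3-[(2,6-dimethoxyphenoxy)acetyl]oxazolidin-2-one with aldehyde 3 (Bu2BOTf, i-Pr2NEt), then LiBH4 removal of the auxiliary, which gives diol 12 directly.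

2. **Step 16 (Pd(II) dehydrogenation/oxidative boron-Heck).** The valuable boronate may homocouple or protodeboronate, and silyl ethers may be lost at 100 °C. Fallback: build the pyranone by Pd-catalysed carbonylative Sonogashira annulation instead. This uses 2-iodo-3,5-bis(silyloxy)phenol (NIS on 16) and the terminal aryl alkyne made from 14 (ipso-iodination, Sonogashira with TMS-acetylene, C-desilylation), with CO and Et2NH.

3. **Step 7 (Rh O–H insertion into the hindered, electron-rich phenol).** Arene C–H alkylation or ylide side reactions may compete. Fallback: make 10 without carbene chemistry by alkylating 9 with ethyl bromoacetate (K2CO3), LDA aldol of the aryloxyacetate with 3, then Dess–Martin oxidation.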